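1. The starting material was a small charge, 0.014 M, less than the reagent in each flask. In the theta run it had fallen to 1.0% by 80.0 min, so what I needed to follow was the intermediate.

| flask | starting material | reagent | scavenger | remark | time |
|---|---|---|---|---|---|
| theta | 0.014 M | 0.0252 M | 10 mM | run made earlier |  |
| red | 0.014 M | 0.0250 M | 7.00 mM |  | 4.0 h |
| amber | 0.014 M | 0.0380 M | 7.00 mM |  | 4.0 h |

theta run (percent of the starting material charged)

| time / min | intermediate / % | isomer of the product / % | starting material / % | target / % |
|---|---|---|---|---|
| 12.0 | 48.6 | 0.7 | 26.2 | 23.9 |
| 25.0 | 40.6 | 2.8 | 13.6 | 43.7 |
| 40.0 | 35.7 | 4.0 | 5.9 | 54.6 |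
| 50.0 | 33.6 | 4.2 | 4.1 | 57.7 |
| 60.0 | 33.2 | 4.7 | 2.7 | 60.0 |
| 80.0 | 31.6 | 6.3 | 1.0 | 61.5 |

(each reading ± 0.3 percentage points)

1. which of these there is most of at the end, counted by the starting material in it, red (isomer of the product / intermediate / target / starting material)
2. which of these there is most of at the end, counted by the starting material in it, amber (isomer of the product / intermediate / target / starting material)
3. how much there is at the end of the one of these that leads, in percent of the starting material charged: red
4. how much there is at the end of the one of these that leads, in percent of the starting material charged: amber

- no earlier run changes the charge of scavenger; that part of a forecast is a guess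

2. In theta, c(target)/c(intermediate) read 1.08 at 25.0 min and 1.95 at 80.0 min. I called this last reading R, the holding ratio c(target)/c(intermediate) that a reversible step reaches: an equilibrium constant as read.

3. I then asked which concentration sets the rate. I tried a net rate k(c(intermediate) − c(target)/R), first order, with no reagent in it. Theta gave k = 0.0559 /min between 12.0 min and 25.0 min, and 0.0641 /min between 50.0 min and 80.0 min, the late value higher than the early one. I took that as one constant and the plateau as an equilibrium. No earlier run changes the reagent or the scavenger, so this was my judgement.

4. I ran the isomer on in a straight line from its theta gain, which gave 16.5% at 4.0 h. Target is then the share R/(1+R) of the remainder, 55.2%, and my reckoning gave that for both red and amber.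

5. The forecast also put target first in red and target first in amber, but it gave 64% (55% to 73%) for red and 80% (66% to 90%) for amber, both higher than my figure . Its grounds for amber were: “Amber has excess reagent, so intermediate clears”.

6. Target led in both flasks, with 57.1% in red and 56.8% in amber.

    starting material + reagent → intermediate + released group (k = 0.170 /M/s)
    scavenger + released group → scavenged by-product (k = 2.20 /M/s)
    intermediate ⇌ isomer of the product (K = 2.80, k = 3.60 × 10⁻⁵ /s)
    reagent + released group ⇌ idle adduct, settled at all times (K = 9500 /M)
    intermediate ⇌ target (K = 2.00, k = 9.10 × 10⁻⁴ /s)

7. Red ended with 17% of its reagent charge left and amber with 43%, yet their target differed by 0.30 percentage points, and in amber the step from intermediate to target had half of its turnover up to the asked time behind it by 0.187 h, far earlier than the 4.0 h asked. With amber's isomer at 15.3%, R gives 55.9% of target, and the flask held 56.8%.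

8. The neighbour is amber itself, read at 15 h. With its isomer at 35.8%, R gives 42.4% of target, and the computed amount is 43.0%.

The earlier runs and the new flask are calculated from invented constants.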